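Add the two products in the autumn run at its first sample, and 38.0% of the charge is left over, in forms these readings do not name. At its last sample the leftover is 41.0%. The readings scatter by 2 percentage points, so you can't tell these apart, and the autumn run reads as stopped by its first sample.

| setting | autumn | spring | dawn | flask |
|---|---|---|---|---|
| starting material | 1 mM | 1 mM | 1.5 mM | 1.0 mM |
| coupling partner | 2.8 mM | 4.4 mM | 2 mM | 2.00 mM |
| capture agent | 0.10 mM | 0.10 mM | 0.10 mM | 0.100 mM |
| remark | run made earlier | run made earlier | run made earlier |  |
| time |  |  |  | 2.0 h |

- autumn (time / min: first product / %, double product / %): 15.0: 47, 15; 30.0: 45, 13; 40.0: 48, 17; 60.0: 48, 12; 80.0: 49, 14; 90.0: 47, 12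
- spring (time / min: first product / %, double product / %): 15.0: 18, 9; 30.0: 25, 12; 40.0: 22, 4; 60.0: 20, 7; 80.0: 22, 8; 90.0: 20, 8
- dawn (time / min: first product / %, double product / %): 20.0: 62, 7; 40.0: 66, 11; 60.0: 63, 8; 80.0: 65, 9; 90.0: 69, 9

(readings scatter by 2 percentage points)

- the analysis behind the earlier runs scatters by 2 percentage points, standard deviation

- equivalents of coupling partner to starting material, everything else as given, that leave most first product at 2.0 h
- the amount of first product then, in percent of the starting material charged
- the amount of first product with the amounts as given

Take that first sample time as a rough estimate of the longest half-life for whatever keeps the run going.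

count = 2.0 h / 15.0 min = 8.00

surviving share, estimated = 0.5^count = 0.391%

This is the half-life count: the time asked over that estimated half-life.

Turn the time first. With that count, you expect no gain from waiting.

Turn the coupling partner next. At 60.0 min, first product reads 63% in the dawn run at 1.33 equivalents, 48% in the autumn run at 2.80 and 20% in the spring run at 4.40. Across these runs, fewer equivalents go with more first product. The flask, at 2.00 equivalents, lies between dawn and autumn, so my figure is their midpoint, 55.5%.

The starting material changes in the dawn run together with the ratio, so you can't separate the two. The capture agent is not varied in these runs, so they are silent on it.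

The forecast gives 60% for the flask, more than my figure, and 70% at 1.5 equiv. Its ground: “Lowering the coupling partner improves both conversion and selectivity until it becomes limiting”.

The flask gives 59.4%, and 62.9% at 1.55 equiv.

    coupling partner + first product → double product + released group (k = 18.2 /M/s)
    starting material + coupling partner → first product + released group (k = 125 /M/s)
    first product + capture agent → trapped intermediate (k = 54.9 /M/s)
    coupling partner + double product → tris adduct + released group (k = 80.9 /M/s)
    coupling partner + tris adduct → tetra adduct + released group (k = 79.0 /M/s)
    coupling partner → decomposed reagent (k = 0.0208 /s)

In the flask, first product is 59.4% at 0.200 h and 59.4% at 20.0 h. Count on the coupling partner in a neighbouring flask charged with 0.800 equiv, where it is the limiting reagent. The same 8.00 half-lives give an estimated 0.391% of its charge at 2.00 h. The neighbour holds 0% of it then. Its first product is 45.6%, and 40% of its starting material is still there.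

The readings are simulated with constants of no real substance; the scatter is artificial.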